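**Strategy**

Labdane numbering is used. Ring A (C1–C2–C3–C4–C5–C10) carries the C1 oxygen and the C4 ester in a 1,4-relationship beside the C5–C10 ring fusion: the imprint of a 2-oxydiene/enoate cycloaddition. Disconnecting C3–C4 and C5–C10 opens rings A and B together to an acyclic triene, a 2-silyloxydiene (C3=C2–C1(OTBS)=C10) joined through C9–C8(=CH2)–C7–C6 to a (Z)-2-methylenoate (C4=C5). One thermal intramolecular Diels–Alder reaction closes both rings and sets C4, C5 and C10 from the lone stereocentre C9, itself made by Rh(acac)(C2H4)2/(S)-BINAP-catalysed conjugate addition to a lactone that masks C1 and C12. The dienyl side chain follows by two Wittig reactions.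

Key step: step 9

Remarks on the chemistry:
- Numbering: C1–C10 ring carbons, C11–C16 side chain, C17 exocyclic methylene, C19 ester carbon, C20 angular methyl.
- Assumption: Rh/(S)-BINAP is taken to add to 5,6-dihydro-2H-pyran-2-one with the facial sense established for 2-cyclohexenone; if the sense were opposite, (R)-BINAP would be used.
- The C10 configuration in 7–10 is drawn as the expected trans epimer; it is of no consequence because C10 becomes sp2 in step 8.

**Route**

Step 1
Reactants: 1 (1,3-dioxolan-2-ylmethyl)magnesium bromide; 2 2,3-dibromoprop-1-ene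
Product: 3 2-(3-bromobut-3-en-1-yl)-1,3-dioxolane
Conditions: Li2CuCl4 (3 mol%), THF, 0 °C → rt
Reagents that add atoms: none
Why: Copper-catalysed Grignard cross-coupling at the allylic bromide of 2 (SN2 and SN2′ give the same product, the vinylic bromide is inert) should deliver the C17=C8(Br)–C7–C6–C5 unit with C5 masked as a dioxolane, and no stereocentre is formed.

Step 2
Reactants: 3 2-(3-bromobut-3-en-1-yl)-1,3-dioxolane
Product: 4 2-[4-(1,3-dioxolan-2-yl)but-1-en-2-yl]-4,4,5,5-tetramethyl-1,3,2-dioxaborolane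
Conditions: B2pin2, PdCl2(PPh3)2 (3 mol%), PPh3, KOPh, PhMe, 50 °C
Reagents that add atoms: bis(pinacolato)diboron, CC1(C)OB(OC1(C)C)B1OC(C)(C)C(C)(C)O1
Why: Miyaura borylation under the weak-base conditions used for alkenyl halides should convert C8–Br into C8–B without touching the acetal, and no stereocentre is formed.

Step 3
Reactants: 4 2-[4-(1,3-dioxolan-2-yl)but-1-en-2-yl]-4,4,5,5-tetramethyl-1,3,2-dioxaborolane; 5 5,6-dihydro-2H-pyran-2-one
Product: 6 (4S)-4-[4-(1,3-dioxolan-2-yl)but-1-en-2-yl]oxan-2-one
Conditions: Rh(acac)(C2H4)2 (3 mol%), (S)-BINAP (3.3 mol%), dioxane/H2O 10:1, 100 °C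
Reagents that add atoms: none
Why: The Hayashi–Miyaura asymmetric 1,4-addition creates C9, the (S)-BINAP-bound alkenylrhodium species adding to the enantioface that gives the (S)-lactone by analogy with (S)-3-arylcyclohexanones, while the lactone keeps C1 and C12 at different oxidation levels.

Step 4
Reactants: 6 (4S)-4-[4-(1,3-dioxolan-2-yl)but-1-en-2-yl]oxan-2-one
Product: 7 (3R,4S)-4-[4-(1,3-dioxolan-2-yl)but-1-en-2-yl]-3-methyloxan-2-one
Conditions: LiN(i-Pr)2, THF, −78 °C; MeI, −78 → −40 °C
Reagents that add atoms: iodomethane, CI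
Why: Lactone enolate alkylation should install C20 on C10 anti to the adjacent C9 substituent (trans), a configuration that is later erased.

Step 5
Reactants: 7 (3R,4S)-4-[4-(1,3-dioxolan-2-yl)but-1-en-2-yl]-3-methyloxan-2-one
Product: 8 4-[(3R,4S)-3-methyl-2-oxooxan-4-yl]pent-4-enal
Conditions: 1 M aq. HCl (cat.), THF, rt
Reagents that add atoms: water, O
Why: Acid-catalysed acetal hydrolysis should free the C5 aldehyde, the δ-lactone and the 1,1-disubstituted alkene being stable to dilute aqueous acid at room temperature.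

Step 6
Reactants: 8 4-[(3R,4S)-3-methyl-2-oxooxan-4-yl]pent-4-enal
Product: 9 methyl (2Z)-2-methyl-6-[(3R,4S)-3-methyl-2-oxooxan-4-yl]hepta-2,6-dienoate
Conditions: (CF3CH2O)2P(O)CH(CH3)CO2CH3, KN(SiMe3)2, 18-crown-6, THF, −78 °C
Reagents that add atoms: methyl 2-[bis(2,2,2-trifluoroethoxy)phosphoryl]propanoate, COC(=O)C(C)P(=O)(OCC(F)(F)F)OCC(F)(F)F
Why: The Still–Gennari olefination should give the (Z)-2-methyl-2-enoate (C4=C5, ester cis to C6) under kinetic control, the preformed phosphonate anion being too weak a base to enolise the lactone.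

Step 7
Reactants: 9 methyl (2Z)-2-methyl-6-[(3R,4S)-3-methyl-2-oxooxan-4-yl]hepta-2,6-dienoate
Product: 10 methyl (2Z,7S,8R)-7-(2-hydroxyethyl)-2,8-dimethyl-6-methylidene-9-oxoundeca-2,10-dienoate
Conditions: CH2=CHMgBr (1.15 equiv), THF, −78 °C; then H2O
Reagents that add atoms: vinylmagnesium bromide, C=C[Mg]Br
Why: Mono-addition of a Grignard reagent to a δ-lactone should stop at the magnesium lactolate at −78 °C and give the δ-hydroxy vinyl ketone on work-up, the hindered conjugated α-methyl enoate being much less electrophilic and C9 untouched.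

Step 8
Reactants: 10 methyl (2Z,7S,8R)-7-(2-hydroxyethyl)-2,8-dimethyl-6-methylidene-9-oxoundeca-2,10-dienoate
Product: 11 methyl (2Z,7R,8Z)-9-[(tert-butyldimethylsilyl)oxy]-7-{2-[(tert-butyldimethylsilyl)oxy]ethyl}-2,8-dimethyl-6-methylideneundeca-2,8,10-trienoate
Conditions: TBSOTf (2.4 equiv), Et3N (4 equiv), CH2Cl2, −78 → 0 °C
Reagents that add atoms: tert-butyldimethylsilyl trifluoromethanesulfonate, CC(C)(C)[Si](C)(C)OS(=O)(=O)C(F)(F)F
Why: Silyl triflate/amine soft enolisation should silylate the primary alcohol and turn the enone into the 2-silyloxydiene by deprotonation at C10 (the only enolisable position), the (Z)-enol ether with C9 cis to OTBS and the small C20 methyl cis to the vinyl group being favoured because it minimises A(1,3) strain with the vinyl group.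

Step 9
Reactants: 11 methyl (2Z,7R,8Z)-9-[(tert-butyldimethylsilyl)oxy]-7-{2-[(tert-butyldimethylsilyl)oxy]ethyl}-2,8-dimethyl-6-methylideneundeca-2,8,10-trienoate
Product: 13 methyl (1R,4aS,5R,8aS)-5-(2-hydroxyethyl)-1,4a-dimethyl-6-methylidene-4-oxodecahydronaphthalene-1-carboxylate, via bis-silyl cycloadduct 12 (not isolated)
Conditions: PhMe (0.01 M), BHT (cat.), sealed tube, 170 °C; then 48% aq. HF, MeCN, 0 °C → rt
Reagents that add atoms: none
Why: On heating, triene 11 should undergo a concerted, asynchronous intramolecular Diels–Alder reaction (type 1, 1,7,9-decatriene; closest known type: the cyclisation of 2-silyloxytrienes made by enol silylation of trienones) in which the nucleophilic enol ether carbon C10 of the diene C3=C2–C1(OTBS)=C10 bonds to the β-carbon C5 of the enoate and C3 to C4, tether and polarity (C1–O para to the ester) imposing the same regiochemistry. Ring A is closed by the [4+2] cyclisation itself and ring B by the four-atom tether C9–C8–C7–C6 in the fused mode through a chair-like arrangement. C10 is controlled by C9: H9 eclipses the C10=C1 bond to avoid A(1,3) strain with the C1–OTBS group, so the dienophile held by C8 reaches C10 on the face anti to C11, and C11 ends cis to C20. C5 is controlled by the exo position of the tether in the chair-like transition state that leads to the trans-decalin (H5 anti to C20), and C4 by suprafacial transfer of the Z-geometry, which puts the ester exo (cis to C6, hence 1,3-diaxial cis to C20) and the α-methyl endo. The selectivity needed is trans over cis ring fusion together with cycloaddition faster than a [1,5]-hydrogen shift from C20; the (Z)-enol ether geometry (tether outside, methyl inside), the methyl-endo/ester-exo preference of α-methylacrylic esters and the C20/C4-methyl repulsion in the cis-fused alternative should secure the former, dilution and a radical inhibitor the latter. Aqueous HF then cleaves the silyl enol ether (protonation at C2, no stereocentre) and the primary silyl ether of 12 without isolation.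

Step 10
Reactants: 13 methyl (1R,4aS,5R,8aS)-5-(2-hydroxyethyl)-1,4a-dimethyl-6-methylidene-4-oxodecahydronaphthalene-1-carboxylate
Product: 14 methyl (1R,4aS,5R,8aS)-1,4a-dimethyl-6-methylidene-4-oxo-5-(2-oxoethyl)decahydronaphthalene-1-carboxylate
Conditions: Dess–Martin periodinane, CH2Cl2, rt
Reagents that add atoms: none
Why: Dess–Martin oxidation of the primary alcohol (which reacts through the open hydroxy ketone form) should give the C12 aldehyde under near-neutral conditions without alkene migration.

Step 11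
Reactants: 14 methyl (1R,4aS,5R,8aS)-1,4a-dimethyl-6-methylidene-4-oxo-5-(2-oxoethyl)decahydronaphthalene-1-carboxylate
Product: 15 methyl (1R,4aS,5R,8aS)-1,4a-dimethyl-6-methylidene-5-[(2E)-3-methyl-4-oxobut-2-en-1-yl]-4-oxodecahydronaphthalene-1-carboxylate
Conditions: Ph3P=C(CH3)CHO, PhMe, 80 °C
Reagents that add atoms: 2-(triphenyl-λ5-phosphanylidene)propanal, CC(C=O)=P(c1ccccc1)(c1ccccc1)c1ccccc1
Why: Wittig olefination with the stabilised α-methyl formyl ylide should react only at the aldehyde (the neopentyl C1 ketone is inert) and give the (E)-trisubstituted enal at C12=C13 under thermodynamic control of oxaphosphetane formation.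

Step 12
Reactants: 15 methyl (1R,4aS,5R,8aS)-1,4a-dimethyl-6-methylidene-5-[(2E)-3-methyl-4-oxobut-2-en-1-yl]-4-oxodecahydronaphthalene-1-carboxylate
Product: 16 methyl (1R,4aS,5R,8aS)-1,4a-dimethyl-6-methylidene-5-[(2E)-3-methylpenta-2,4-dien-1-yl]-4-oxodecahydronaphthalene-1-carboxylate
Conditions: Ph3PCH3Br, KN(SiMe3)2, THF, 0 °C; then 15, −78 → 0 °C
Reagents that add atoms: methylidenetriphenylphosphorane, C=P(c1ccccc1)(c1ccccc1)c1ccccc1
Why: Wittig methylenation at low temperature should convert the unhindered enal aldehyde into the C14=C15 vinyl group faster than the ylide attacks or enolises the hindered C1 ketone, leaving the E-geometry at C12=C13 intact.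

Step 13
Reactants: 16 methyl (1R,4aS,5R,8aS)-1,4a-dimethyl-6-methylidene-5-[(2E)-3-methylpenta-2,4-dien-1-yl]-4-oxodecahydronaphthalene-1-carboxylate
Product: 17 methyl (1R,4S,4aS,5R,8aS)-4-hydroxy-1,4a-dimethyl-6-methylidene-5-[(2E)-3-methylpenta-2,4-dien-1-yl]decahydronaphthalene-1-carboxylate
Conditions: NaBH4, MeOH, 0 °C
Reagents that add atoms: none
Why: In this borohydride reduction the small hydride should add along the axial trajectory on the face anti to the adjacent axial C20 methyl (as in 17-oxo steroids and 8a-methyl-1-decalones), giving the equatorial (1S) alcohol cis to C20.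

Step 14
Reactants: 17 methyl (1R,4S,4aS,5R,8aS)-4-hydroxy-1,4a-dimethyl-6-methylidene-5-[(2E)-3-methylpenta-2,4-dien-1-yl]decahydronaphthalene-1-carboxylate
Product: 18 methyl (1R,4S,4aS,5R,8aS)-4-(acetyloxy)-1,4a-dimethyl-6-methylidene-5-[(2E)-3-methylpenta-2,4-dien-1-yl]decahydronaphthalene-1-carboxylate (CNP0235031.1)
Conditions: Ac2O, DMAP (cat.), pyridine, rt
Reagents that add atoms: acetic anhydride, CC(=O)OC(C)=O
Why: DMAP-catalysed acylation of the equatorial secondary alcohol should give the acetate with retention at C1, the methyl ester and the alkenes being inert.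

**Compound list**

1 | (1,3-dioxolan-2-ylmethyl)magnesium bromide | Br[Mg]CC1OCCO1 | starting material
2 | 2,3-dibromoprop-1-ene | C=C(Br)CBr | starting material
3 | 2-(3-bromobut-3-en-1-yl)-1,3-dioxolane | C=C(Br)CCC1OCCO1 | intermediate
4 | 2-[4-(1,3-dioxolan-2-yl)but-1-en-2-yl]-4,4,5,5-tetramethyl-1,3,2-dioxaborolane | C=C(CCC1OCCO1)B1OC(C)(C)C(C)(C)O1 | intermediate
5 | 5,6-dihydro-2H-pyran-2-one | O=C1C=CCCO1 | starting material
6 | (4S)-4-[4-(1,3-dioxolan-2-yl)but-1-en-2-yl]oxan-2-one | O=C1C[C@@H](C(=C)CCC2OCCO2)CCO1 | intermediate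
7 | (3R,4S)-4-[4-(1,3-dioxolan-2-yl)but-1-en-2-yl]-3-methyloxan-2-one | O=C1[C@H](C)[C@@H](C(=C)CCC2OCCO2)CCO1 | intermediate
8 | 4-[(3R,4S)-3-methyl-2-oxooxan-4-yl]pent-4-enal | O=C1[C@H](C)[C@@H](C(=C)CCC=O)CCO1 | intermediate
9 | methyl (2Z)-2-methyl-6-[(3R,4S)-3-methyl-2-oxooxan-4-yl]hepta-2,6-dienoate | O=C1[C@H](C)[C@@H](C(=C)CC/C=C(/C)C(=O)OC)CCO1 | intermediate
10 | methyl (2Z,7S,8R)-7-(2-hydroxyethyl)-2,8-dimethyl-6-methylidene-9-oxoundeca-2,10-dienoate (in equilibrium with its cyclic hemiketal) | C=CC(=O)[C@H](C)[C@H](CCO)C(=C)CC/C=C(/C)C(=O)OC | intermediate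
11 | methyl (2Z,7R,8Z)-9-[(tert-butyldimethylsilyl)oxy]-7-{2-[(tert-butyldimethylsilyl)oxy]ethyl}-2,8-dimethyl-6-methylideneundeca-2,8,10-trienoate | C=C/C(O[Si](C)(C)C(C)(C)C)=C(C)/[C@H](CCO[Si](C)(C)C(C)(C)C)C(=C)CC/C=C(/C)C(=O)OC | intermediate
12 | methyl (1R,4aS,5R,8aS)-4-[(tert-butyldimethylsilyl)oxy]-5-{2-[(tert-butyldimethylsilyl)oxy]ethyl}-1,4a-dimethyl-6-methylidene-1,2,4a,5,6,7,8,8a-octahydronaphthalene-1-carboxylate (bis-silyl cycloadduct, not isolated) | CC(C)(C)[Si](C)(C)OCC[C@@H]1C(=C)CC[C@H]2[C@@]1(C)C(O[Si](C)(C)C(C)(C)C)=CC[C@@]2(C)C(=O)OC | intermediate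
13 | methyl (1R,4aS,5R,8aS)-5-(2-hydroxyethyl)-1,4a-dimethyl-6-methylidene-4-oxodecahydronaphthalene-1-carboxylate (in equilibrium with its cyclic hemiketal) | OCC[C@@H]1C(=C)CC[C@H]2[C@@]1(C)C(=O)CC[C@@]2(C)C(=O)OC | intermediate
14 | methyl (1R,4aS,5R,8aS)-1,4a-dimethyl-6-methylidene-4-oxo-5-(2-oxoethyl)decahydronaphthalene-1-carboxylate | O=CC[C@@H]1C(=C)CC[C@H]2[C@@]1(C)C(=O)CC[C@@]2(C)C(=O)OC | intermediate
15 | methyl (1R,4aS,5R,8aS)-1,4a-dimethyl-6-methylidene-5-[(2E)-3-methyl-4-oxobut-2-en-1-yl]-4-oxodecahydronaphthalene-1-carboxylate | O=C/C(C)=C/C[C@@H]1C(=C)CC[C@H]2[C@@]1(C)C(=O)CC[C@@]2(C)C(=O)OC | intermediate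
16 | methyl (1R,4aS,5R,8aS)-1,4a-dimethyl-6-methylidene-5-[(2E)-3-methylpenta-2,4-dien-1-yl]-4-oxodecahydronaphthalene-1-carboxylate | C=C/C(C)=C/C[C@@H]1C(=C)CC[C@H]2[C@@]1(C)C(=O)CC[C@@]2(C)C(=O)OC | intermediate
17 | methyl (1R,4S,4aS,5R,8aS)-4-hydroxy-1,4a-dimethyl-6-methylidene-5-[(2E)-3-methylpenta-2,4-dien-1-yl]decahydronaphthalene-1-carboxylate | C=C/C(C)=C/C[C@@H]1C(=C)CC[C@H]2[C@@]1(C)[C@@H](O)CC[C@@]2(C)C(=O)OC | intermediate
18 | methyl (1R,4S,4aS,5R,8aS)-4-(acetyloxy)-1,4a-dimethyl-6-methylidene-5-[(2E)-3-methylpenta-2,4-dien-1-yl]decahydronaphthalene-1-carboxylate (CNP0235031.1) | C=C/C(C)=C/C[C@@H]1C(=C)CC[C@H]2[C@@]1(C)[C@@H](OC(C)=O)CC[C@@]2(C)C(=O)OC | target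

**Step count**

Total steps: 14. Longest linear sequence: 14 steps (1 and 2 to 18).

**Steps most likely to fail**

Step 9 (key cycloaddition). The Z-trisubstituted enoate and the diene terminus bearing an inside methyl may cyclise sluggishly, so that a [1,5]-hydrogen shift from C20 competes. The ring-fusion (exo/endo) selectivity may also erode, and any (E)-enol ether in 11 would not cyclise productively and would return 10 after the HF treatment. The fallback separates the C4 quaternary centre from the cycloaddition. It sets out from aldehyde 8: Wittig olefination with methyl (triphenylphosphoranylidene)acetate should give methyl (2E)-6-[(3R,4S)-3-methyl-2-oxooxan-4-yl]hepta-2,6-dienoate F1. Vinylmagnesium bromide at −78 °C should then give the hydroxy enone methyl (2E,7S,8R)-7-(2-hydroxyethyl)-8-methyl-6-methylidene-9-oxoundeca-2,10-dienoate F2, and TBSOTf/Et3N the silyloxytriene methyl (2E,7R,8Z)-9-[(tert-butyldimethylsilyl)oxy]-7-{2-[(tert-butyldimethylsilyl)oxy]ethyl}-8-methyl-6-methylideneundeca-2,8,10-trienoate F3. This unhindered (E)-enoate should cyclise at lower temperature through the ester-endo, trans-fused chair transition state to the C4–H cycloadduct methyl (1S,4aR,5R,8aR)-4-[(tert-butyldimethylsilyl)oxy]-5-{2-[(tert-butyldimethylsilyl)oxy]ethyl}-4a-methyl-6-methylidene-1,2,4a,5,6,7,8,8a-octahydronaphthalene-1-carboxylate F4. Deprotonation of F4 with LiN(i-Pr)2 and methylation with MeI on the equatorial face anti to C20 (the classical alkylation of C4 ester enolates of trans-decalins, which leaves the ester axial) comes back to the route at cycloadduct 12, which is desilylated to 13 as in step 9.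

Step 7 (vinyl Grignard addition to the lactone). The lactolate may collapse early and the liberated vinyl ketone may take up a second equivalent of Grignard reagent, or the reagent may attack the enoate. The fallback sets out from lactone 9: aminolysis with Me(MeO)NH·HCl/Me3Al in CH2Cl2 should open only the lactone to the hydroxy amide methyl (2Z,7S,8R)-7-(2-hydroxyethyl)-9-[methoxy(methyl)amino]-2,8-dimethyl-6-methylidene-9-oxonon-2-enoate F5. Vinylmagnesium bromide (2.2 equiv, 0 °C, cold acidic quench) should then stop at the chelated tetrahedral intermediate and come back to the route at hydroxy enone 10.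

Step 13 (C1 reduction). Hydride may be delivered from the C20 face (equatorial attack), which would give the axial C1 epimer. The fallback sets out from ketone 16 and replaces kinetic hydride delivery by electron-transfer reduction under thermodynamic control (SmI2, THF/H2O, 0 °C). The ketyl and the derived carbanion should equilibrate to the equatorial oxygen before protonation, and the ester and the diene are not reduced by this reagent. It comes back to the route at alcohol 17 and makes no new compound (F0).

**Further compounds**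

F1 | step 9 | methyl (2E)-6-[(3R,4S)-3-methyl-2-oxooxan-4-yl]hepta-2,6-dienoate | O=C1[C@H](C)[C@@H](C(=C)CC/C=C/C(=O)OC)CCO1
F2 | step 9 | methyl (2E,7S,8R)-7-(2-hydroxyethyl)-8-methyl-6-methylidene-9-oxoundeca-2,10-dienoate | C=CC(=O)[C@H](C)[C@H](CCO)C(=C)CC/C=C/C(=O)OC
F3 | step 9 | methyl (2E,7R,8Z)-9-[(tert-butyldimethylsilyl)oxy]-7-{2-[(tert-butyldimethylsilyl)oxy]ethyl}-8-methyl-6-methylideneundeca-2,8,10-trienoate | C=C/C(O[Si](C)(C)C(C)(C)C)=C(C)/[C@H](CCO[Si](C)(C)C(C)(C)C)C(=C)CC/C=C/C(=O)OC
F4 | step 9 | methyl (1S,4aR,5R,8aR)-4-[(tert-butyldimethylsilyl)oxy]-5-{2-[(tert-butyldimethylsilyl)oxy]ethyl}-4a-methyl-6-methylidene-1,2,4a,5,6,7,8,8a-octahydronaphthalene-1-carboxylate | CC(C)(C)[Si](C)(C)OCC[C@@H]1C(=C)CC[C@H]2[C@@]1(C)C(O[Si](C)(C)C(C)(C)C)=CC[C@@H]2C(=O)OC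
F5 | step 7 | methyl (2Z,7S,8R)-7-(2-hydroxyethyl)-9-[methoxy(methyl)amino]-2,8-dimethyl-6-methylidene-9-oxonon-2-enoate | CON(C)C(=O)[C@H](C)[C@H](CCO)C(=C)CC/C=C(/C)C(=O)OC
F0 | step 13 | none | none
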